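The earlier runs and the new flask are calculated on assumed constants; scatter was added.

Read at 2.00 min or at 25.0 min, Monday's target is 82.0 % or 81.4 %. Like a step response long past its time constant, that run has stopped moving, so you ask where the new flask stops, not when.

| flask | starting material | coupling partner | remark | time |
|---|---|---|---|---|
| Monday's | 0.70 mM | 0.75 mM (fed, over 6.0 s) | run made earlier; the fed solution adds 0.20 times the starting volume |  |
| Wednesday's | 1.1 mM | 0.75 mM (fed, over 6.0 s) | run made earlier; the fed solution adds 0.20 times the starting volume |  |
| Tuesday's | 0.50 mM | 1.1 mM (fed, over 6.0 s) | run made earlier; the fed solution adds 0.20 times the starting volume |  |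
| flask | 0.50 mM | 0.750 mM (fed, over 6.0 s) | the fed solution adds 0.20 times the starting volume | 30 min |

| run | time / min | target / % |
|---|---|---|
| Monday's | 2.00 | 82.0 |
| Monday's | 6.00 | 82.1 |
| Monday's | 12.0 | 82.8 |
| Monday's | 15.0 | 82.6 |
| Monday's | 25.0 | 81.4 |
| Wednesday's | 2.00 | 66.9 |
| Wednesday's | 6.00 | 67.3 |
| Wednesday's | 12.0 | 68.2 |
| Wednesday's | 15.0 | 67.7 |
| Wednesday's | 25.0 | 69.2 |
| Tuesday's | 2.00 | 91.1 |
| Tuesday's | 4.00 | 91.2 |
| Tuesday's | 6.00 | 90.4 |
| Tuesday's | 12.0 | 90.8 |
| Tuesday's | 25.0 | 91.0 |

(readings scatter by 0.5 percentage points)

- charges are per starting volume, the dose included; the dosed solution carries all of it
- a reading or a percentage of target counts all its forms, free or not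
- the reaction counts as stopped when no species that holds the starting material changes by six tenths of a point or more over the second half of the time

1. which holds at 30 min: what has brought the reaction to rest, or that it has not come to rest (the coupling partner has run out first / forward and back rates have come level / it is still moving / all of the starting material has reacted)
2. amount of target at 30 min, in percent of the starting material charged

So freeze time and take the partner roof ρ: the target that the charged coupling partner can make at one partner per target, in percent of the starting material charged. It is charge over charge, 150 % for the flask. Wednesday's ρ is 68.2 % and its reading at 12.0 min is 68.2 %, so that reading stands at the roof. Monday's ρ is 107 %, and its target stays under it.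

Now I bracket the flask. Tuesday holds the same starting material with more partner, so I take its 91.0 % as the bound from above. Monday holds the flask's partner with more starting material, so its 82.1 % bounds from below. Suppose Monday's shortfall shrinks at least in proportion to the starting material charged: my lower bound rises to 87.2 %. If the partner goes into target and nowhere else, one partner per target, these bounds leave 39.3 % to 41.9 % of the partner's charge unspent in the flask, so I name starting material the limiting reagent.

The forecast says 87 %, at my lower edge, and the coupling partner has run out first: “Partner then disappears before starting material is finished”. There we differ.

The flask gives 88.6 %, and all of the starting material has reacted.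

    starting material ⇌ intermediate + leaving ligand (K = 1.60 × 10⁻⁷ M, k = 0.570 /s)
    starting material + leaving ligand → side product (k = 76.0 /M/s)
    starting material + target ⇌ idle adduct, settled at all times (K = 750 /M)
    leaving ligand → by-product carried off (k = 0.00960 /s)
    coupling partner + intermediate → target (k = 4.30 × 10⁵ /M/s)

For the flask, the target over ρ leaves 40.9 % of the partner, and 41 % of its charge stands there at 30.0 min, with 11.4 % side product. Now take the neighbouring flask with 1.2 mM of starting material, other charges held. Its ρ is 62.5 %, under 100 percent, and it gives 62.5 % target, with 0 % of the partner left and 2.1 % of the starting material still unbound.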